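**Retrosynthetic overview**
1. Target 6 ⇐ twofold deoxybromination/aromatisation of 5,5'-dibromo-3,3'-bioxindole 4: both C2–Br bonds come from lactam C=O groups, so no indole is ever brominated electrophilically.
2. 4 ⇐ two-electron reduction of 5,5'-dibromoisoindigo 3.
3. 3 ⇐ aldol condensation of 5-bromoisatin 1 with 5-bromooxindole 2: the C3–C3' bond is made as a C=C, so no biaryl coupling or oxidative indole dimerisation is used.
4. Ring order: both five-membered lactam rings are bought preformed, and the two pyrrole rings only become aromatic indoles in the last step.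

Assumption: the SMILES carries no stereodescriptor and the molecule has no stereocentre, so the 3,3'-axis is treated as configurationally undefined and no enantiocontrol is needed.

**Step 1**
Reactants: 1 5-bromoisatin; 2 5-bromooxindole
Product: 3 (E)-5,5'-dibromoisoindigo
Conditions: AcOH, conc. HCl (cat.), reflux, 24 h; filter the precipitate, wash with H2O, EtOH and EtOAc
Reagents that add atoms: none
Why: Acid-catalysed aldol condensation of the oxindole enol onto the isatin C3 ketone followed by dehydration gives the thermodynamically preferred E-alkene, which precipitates and drives the reaction.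

**Step 2**
Reactants: 3 (E)-5,5'-dibromoisoindigo
Product: 4 5,5'-dibromo-3,3'-bioxindole (meso/dl mixture)
Conditions: Zn dust (6 equiv), AcOH–THF 1:1, 60 °C, N2; filter hot, precipitate with degassed H2O
Reagents that add atoms: none
Why: Dissolving-metal conjugate reduction (electron transfer then protonation) of the very electron-poor central alkene leaves the aryl C–Br bonds alone; the two new C3 centres form unselectively, which does not matter because both are erased in step 3.

**Step 3**
Reactants: 4 5,5'-dibromo-3,3'-bioxindole
Product: 6 rivularin-c (2,2',5,5'-tetrabromo-1H,1'H-3,3'-biindole), via bis-dibromophosphate imidate 5 (not isolated)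
Conditions: POBr3 (3 equiv), ClCH2CH2Cl, 80 °C, N2; then imidazole (2.5 equiv), 80 °C; cold aq. NaHCO3 quench
Reagents that add atoms: phosphoryl tribromide, O=P(Br)(Br)Br
Why: Twofold Vilsmeier-type lactam activation, in which each oxindole C=O is O-phosphorylated to imidate 5 and bromide then displaces the phosphate at C2 by addition–elimination, with tautomerisation to the aromatic 1H-indole as the driving force, as in the known oxindole to 2-bromoindole deoxybromination; both sp3 C3 centres of 4 disappear, so the meso/dl mixture converges and no stereocentre remains.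

**Compound list**
1 | 5-bromoisatin (5-bromoindoline-2,3-dione) | O=C1Nc2ccc(Br)cc2C1=O | starting material
2 | 5-bromooxindole (5-bromoindolin-2-one) | O=C1Cc2cc(Br)ccc2N1 | starting material
3 | (E)-5,5'-dibromoisoindigo ((E)-5,5'-dibromo-[3,3'-biindolinylidene]-2,2'-dione) | O=C1Nc2ccc(Br)cc2/C1=C1\C(=O)Nc2ccc(Br)cc21 | intermediate
4 | 5,5'-dibromo-3,3'-bioxindole (5,5'-dibromo-[3,3'-biindoline]-2,2'-dione; meso/dl mixture, C3 and C3' undefined) | O=C1Nc2ccc(Br)cc2C1C1C(=O)Nc2ccc(Br)cc21 | intermediate
5 | 5,5'-dibromo-1H,1'H-3,3'-biindole-2,2'-diyl bis(phosphorodibromidate), not isolated | O=P(Br)(Br)Oc1[nH]c2ccc(Br)cc2c1-c1c(OP(=O)(Br)Br)[nH]c2ccc(Br)cc12 | intermediate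
6 | rivularin-c (2,2',5,5'-tetrabromo-1H,1'H-3,3'-biindole) | Brc1ccc2[nH]c(Br)c(-c3c(Br)[nH]c4ccc(Br)cc34)c2c1 | target

**Total step count:** 3. **Longest linear sequence:** 3 (both partners of step 1 are commercial).

**Steps most likely to fail, with fallbacks**

Step 3 (highest risk). A half-activated intermediate could close intramolecularly through the second lactam oxygen to a furan-bridged diindole, 4 could re-oxidise to 3 in air, and free N–H 2-bromoindoles are acid-labile. Excess POBr3, an inert atmosphere and imidazole buffering address these. The fallback sets out from 4 and comes back at 6. BH3·THF (THF, 0 °C to reflux) reduces both lactams to hemiaminal borates that eliminate to give 5,5'-dibromo-1H,1'H-3,3'-biindole F1. NBS (2.0 equiv, THF, −78 to 0 °C) then brominates the only open pyrrole positions, C2 and C2', since C3 is blocked. This is the conventional late-stage electrophilic bromination, held in reserve.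

Step 2. The suspension of insoluble 3 may reduce sluggishly, and prolonged heating with Zn risks some aryl debromination. The fallback sets out from 3 and comes back at 4 by a solubilising protecting-group detour. Boc2O and DMAP (cat.) in THF give soluble di-tert-butyl (E)-5,5'-dibromo-2,2'-dioxo-[3,3'-biindolinylidene]-1,1'-dicarboxylate F2. Homogeneous electron-transfer reduction with Na2S2O4/NaHCO3 in THF–H2O at room temperature, which cannot touch C–Br, gives di-tert-butyl 5,5'-dibromo-2,2'-dioxo-[3,3'-biindoline]-1,1'-dicarboxylate F3. TFA in CH2Cl2 then removes both Boc groups to return 4.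

Step 1 (lowest risk). The condensation could stall at the aldol adduct or be slowed by poor solubility. The fallback sets out from 1 alone and comes back at 3 by deoxygenative homodimerisation. P(NEt2)3 (1.1 equiv per isatin, CH2Cl2, −60 °C to room temperature) forms a Kukhtin–Ramirez adduct at the C3 ketone. This adduct acts as a carbene equivalent toward a second molecule of 1 and gives 5,5''-dibromodispiro[indoline-3,2'-oxirane-3',3''-indoline]-2,2''-dione F4, which is not isolated. A second equivalent of the phosphine deoxygenates F4 to 3.

**Further compounds**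
F1 | step 3 | 5,5'-dibromo-1H,1'H-3,3'-biindole | Brc1ccc2[nH]cc(-c3c[nH]c4ccc(Br)cc34)c2c1
F2 | step 2 | di-tert-butyl (E)-5,5'-dibromo-2,2'-dioxo-[3,3'-biindolinylidene]-1,1'-dicarboxylate | O=C1N(C(=O)OC(C)(C)C)c2ccc(Br)cc2/C1=C1\C(=O)N(C(=O)OC(C)(C)C)c2ccc(Br)cc21
F3 | step 2 | di-tert-butyl 5,5'-dibromo-2,2'-dioxo-[3,3'-biindoline]-1,1'-dicarboxylate (meso/dl mixture) | O=C1N(C(=O)OC(C)(C)C)c2ccc(Br)cc2C1C1C(=O)N(C(=O)OC(C)(C)C)c2ccc(Br)cc21
F4 | step 1 | 5,5''-dibromodispiro[indoline-3,2'-oxirane-3',3''-indoline]-2,2''-dione (diastereomer mixture) | O=C1Nc2ccc(Br)cc2C13OC34C(=O)Nc5ccc(Br)cc45
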